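**Retrosynthetic overview**

1. Numbering: lactone O1, C2 (C=O), C3 (=CH2), C3a, C4 (acyloxy), C5 (side chain C1'–C4'), C6 (methyl), C7, C7a. The 2-methylbutanoate, the C4 oxygen (allylic hydroxylation on the convex face) and the C3 methylene (aminomethylation, elimination) are late additions to a cis-fused lactone.
2. Key disconnection: the O1–C2 bond of the lactone (ring B) together with the C7a–H bond. The cis-lactone comes from a 2-oxocyclohex-4-enyl acetate by enzymatic reduction of the C7a ketone while the neighbouring C3a equilibrates.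
3. Feature that carries the plan: carbons C3a, C4, C5, C6, C7 and C7a of the carbocycle (ring A) are a masked anisole with OMe on C7a, the acetic acid arm on C3a, the chain on C5 and the methyl on C6. The unsubstituted C4 and C7 are para to each other, so Birch reduction can only leave C5=C6 and a masked C7a ketone next to an epimerisable C3a.
4. The arene comes from 3-methylanisole and succinic anhydride: Friedel–Crafts acylation para to OMe, methylenation, asymmetric hydrogenation (C1'), reduction, bromination ortho to OMe, palladium-catalysed arylation of an acetate enolate.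
5. Ring order: ring A is present from the start as the arene and is dearomatised in step 7; ring B is closed in step 9.

Key step: step 9

Assumption: the antipode of the spiro phosphine–oxazoline ligand (step 3) and the ketoreductase variant (step 9) are fixed by a preliminary screen so that the configurations drawn are the ones delivered.

**Route**

Step 1
Reactants: 1 3-methylanisole; 2 succinic anhydride
Product: 3 4-(4-methoxy-2-methylphenyl)-4-oxobutanoic acid
Conditions: AlCl3 (2.2 equiv), CH2Cl2, 0 °C to rt; aq. HCl
Reagents that add atoms: none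
Why: Friedel–Crafts acylation, in which the methoxy group directs the acylium ion to its para position (also ortho to the methyl group), so the future side chain sits para to the oxygenated carbon.

Step 2
Reactants: 3 4-(4-methoxy-2-methylphenyl)-4-oxobutanoic acid
Product: 4 4-(4-methoxy-2-methylphenyl)pent-4-enoic acid
Conditions: Ph3PCH3Br (2.5 equiv), KOt-Bu (3.5 equiv), THF, 0 to 50 °C; aq. HCl
Reagents that add atoms: methyltriphenylphosphonium bromide, C[P+](c1ccccc1)(c1ccccc1)c1ccccc1.[Br-]
Why: Wittig methylenation of the aryl ketone, run on the potassium carboxylate, which the excess ylide tolerates.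

Step 3
Reactants: 4 4-(4-methoxy-2-methylphenyl)pent-4-enoic acid
Product: 5 (4S)-4-(4-methoxy-2-methylphenyl)pentanoic acid
Conditions: H2 (6 atm), [Ir(cod)(L)]B[3,5-(CF3)2C6H3]4 (1 mol%; L = chiral 7-(diarylphosphino)-7'-(4-benzyloxazolin-2-yl)-1,1'-spirobiindane), Et3N (0.5 equiv), MeOH, rt
Reagents that add atoms: none
Why: Carboxy-directed iridium-catalysed asymmetric hydrogenation of a 1,1-disubstituted alkene, in which the bound carboxylate and the spiro P,N ligand pocket select the alkene face and set C1' as S.

Step 4
Reactants: 5 (4S)-4-(4-methoxy-2-methylphenyl)pentanoic acid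
Product: 6 (4S)-4-(4-methoxy-2-methylphenyl)pentan-1-ol
Conditions: LiAlH4, THF, 0 °C to rt; Fieser work-up
Reagents that add atoms: none
Why: Hydride reduction of the carboxylic acid to the primary alcohol; C1' is not alpha to the carbonyl and cannot epimerise.

Step 5
Reactants: 6 (4S)-4-(4-methoxy-2-methylphenyl)pentan-1-ol
Product: 7 (4S)-4-(5-bromo-4-methoxy-2-methylphenyl)pentan-1-ol
Conditions: NBS (1.05 equiv), MeCN, 0 °C to rt, dark
Reagents that add atoms: N-bromosuccinimide, O=C1CCC(=O)N1Br
Why: Electrophilic aromatic bromination at the one open position that is ortho to the methoxy group, para to the methyl group and not flanked by two substituents, which is the future C3a.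

Step 6
Reactants: 7 (4S)-4-(5-bromo-4-methoxy-2-methylphenyl)pentan-1-ol
Product: 9 arylacetic acid (2-[5-[(2S)-5-hydroxypentan-2-yl]-2-methoxy-4-methylphenyl]acetic acid), via ethyl arylacetate 8 (not isolated)
Conditions: BrZnCH2CO2Et (3 equiv), Pd2(dba)3 (2 mol%), XPhos (8 mol%), THF, 65 °C; then LiOH, MeOH/H2O, 40 °C; aq. HCl to pH 2
Reagents that add atoms: (2-ethoxy-2-oxoethyl)zinc bromide, CCOC(=O)C[Zn]Br; lithium hydroxide, [Li+].[OH-]
Why: Palladium-catalysed arylation of a zinc ester enolate (Reformatsky reagent, Negishi-type coupling at zerovalent palladium) tolerates the free hydroxyl at the cost of one equivalent of the zinc reagent, and saponification in the same flask gives the acid needed for the dissolving-metal step.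

Step 7
Reactants: 9 arylacetic acid
Product: 11 keto acid (2-[5-[(2S)-5-hydroxypentan-2-yl]-4-methyl-2-oxocyclohex-4-en-1-yl]acetic acid, both ring C1 epimers), via dihydroanisole acid 10 (not isolated)
Conditions: Li (12 equiv), NH3(l)/THF/t-BuOH, −78 to −33 °C; NH4Cl; evaporate NH3; then (CO2H)2, THF/H2O, 0 °C to rt
Reagents that add atoms: water, O
Why: Birch reduction, in which the lithium carboxylate and alkoxide are inert to solvated electrons and protonation falls on the two unsubstituted, mutually para ring carbons (C4 and C7), leaving C5=C6 and the enol ether C7a=C3a; oxalic acid then hydrolyses only the enol ether by protonation at C3a, a medium too weak to move C5=C6 into conjugation.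

Step 8
Reactants: 11 keto acid
Product: 12 keto ester (methyl 2-[5-[(2S)-5-hydroxypentan-2-yl]-4-methyl-2-oxocyclohex-4-en-1-yl]acetate, both ring C1 epimers, i.e. epimeric at C3a)
Conditions: TMSCHN2 (1.3 equiv), PhMe/MeOH 4:1, 0 °C
Reagents that add atoms: (trimethylsilyl)diazomethane, C[Si](C)(C)C=[N+]=[N-]
Why: O-methylation of the carboxylic acid by a diazoalkane under neutral conditions, so that neither acid nor base is present to shift the beta,gamma-alkene, and the primary alcohol is not alkylated without a Lewis acid.

Step 9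
Reactants: 12 keto ester (C3a epimers)
Product: 14 cis-lactone ((3aR,7aR)-5-[(2S)-5-hydroxypentan-2-yl]-6-methyl-3a,4,7,7a-tetrahydro-1-benzofuran-2(3H)-one), via cis-hydroxy ester 13 (not isolated)
Conditions: NADPH-dependent ketoreductase (alcohol dehydrogenase variant chosen from a panel), NADP+ (cat.), i-PrOH (15% v/v), K2HPO4/KH2PO4 buffer pH 8.5, MgSO4, weakly basic tertiary-amine polystyrene resin, 35 °C; then citric acid to pH 3, EtOAc, rt
Reagents that add atoms: none
Why: The two C3a epimers of 12 interconvert by reversible enolisation toward C3a (general-base catalysis by buffer and resin), while the ketoreductase binds only the (3aR) epimer and passes hydride from NADPH (recycled by i-PrOH) to one face of the C7a carbonyl, giving the (7aR) alcohol cis to the acetate arm. The closest known reaction types are the ketoreductase dynamic kinetic resolution of 2-substituted cycloalkanones and the alcohol-dehydrogenase reduction of 2-oxocycloalkylacetates to cis-fused lactones. Ring B closes by 5-exo-trig acyl substitution of the C7a hydroxyl (O1) on the ester carbon C2 with loss of methanol, which the cis hydroxy ester does readily and which takes the product out of every equilibrium. C7a is set by the enzyme-controlled face of hydride delivery and C3a by the epimer preference of the active site acting on a labile centre, while C1' is remote from any acidic position and stays S. The step needs epimerisation at C3a and reduction to outrun migration of C5=C6 into conjugation through the C7 dienolate; the fully substituted gamma-carbon C5 of the tetrasubstituted alkene slows gamma-protonation and the medium holds no primary or secondary amine (no enamine pathway), but C3a is activated by the ketone alone, so pH, temperature and resin loading are the variables to tune.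

Step 10
Reactants: 14 cis-lactone
Product: 15 silyl ether ((3aR,7aR)-5-[(2S)-5-(tert-butyldimethylsilyloxy)pentan-2-yl]-6-methyl-3a,4,7,7a-tetrahydro-1-benzofuran-2(3H)-one)
Conditions: TBSCl (1.2 equiv), imidazole (2 equiv), CH2Cl2, 0 °C to rt
Reagents that add atoms: tert-butyldimethylsilyl chloride, CC(C)(C)[Si](C)(C)Cl
Why: Silylation of the primary alcohol masks it for the enolate chemistry and keeps it apart from the C4 hydroxyl that is acylated later.

Step 11
Reactants: 15 silyl ether
Product: 16 Mannich base ((3aR,7aR)-3-[(dimethylamino)methyl] derivative of 15, C3 epimers)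
Conditions: LiN(i-Pr)2 (1.2 equiv), THF, −78 °C; CH2=NMe2+ I− (1.5 equiv), −78 °C to rt
Reagents that add atoms: N,N-dimethylmethyleneiminium iodide, C=[N+](C)C.[I-]
Why: Mannich aminomethylation of the lactone lithium enolate with Eschenmoser's salt; the new C3 centre is removed in the next step, and C3a (beta to the carbonyl) is not touched.

Step 12
Reactants: 16 Mannich base
Product: 18 alpha-methylene lactone ((3aR,7aR)-5-[(2S)-5-(tert-butyldimethylsilyloxy)pentan-2-yl]-6-methyl-3-methylidene-3a,4,7,7a-tetrahydro-1-benzofuran-2(3H)-one), via ammonium iodide 17 (not isolated)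
Conditions: MeI (5 equiv), MeOH, rt; then sat. aq. NaHCO3, CH2Cl2, rt
Reagents that add atoms: none
Why: N-Quaternisation followed by E1cB (Hofmann-type) elimination of trimethylamine, the standard finish of the Eschenmoser methylenation.

Step 13
Reactants: 18 alpha-methylene lactone
Product: 19 allylic alcohol ((3aS,4S,7aR)-4-hydroxy derivative of 18; the 3a descriptor changes by CIP priority only)
Conditions: SeO2 (0.3 equiv), t-BuOOH (3 equiv, in decane), CH2Cl2, 0 °C to rt
Reagents that add atoms: tert-butyl hydroperoxide, CC(C)(C)OO (terminal oxidant; its oxygen is relayed by selenium dioxide, O=[Se]=O)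
Why: Riley-type allylic hydroxylation (ene reaction, then [2,3]-sigmatropic shift) in which selenium bonds to the less hindered alkene carbon C6 on the convex face and oxygen is returned suprafacially to the ring methylene C4, so the hydroxyl is cis to H3a (4S); C7 is deactivated by the adjacent lactone oxygen, and the methyl and C1'–H are the less reactive allylic positions.

Step 14
Reactants: 19 allylic alcohol; 20 (2R)-2-methylbutanoic acid
Product: 21 silyl-protected ester ([(3aR,4S,7aR)-5-[(2S)-5-(tert-butyldimethylsilyloxy)pentan-2-yl]-6-methyl-3-methylidene-2-oxo-3a,4,7,7a-tetrahydro-1-benzofuran-4-yl] (2R)-2-methylbutanoate)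
Conditions: DCC (1.5 equiv), DMAP (0.2 equiv), CH2Cl2, 0 °C to rt
Reagents that add atoms: none
Why: Steglich esterification, which acylates the C4 oxygen with retention at C4 and, with catalytic DMAP at low temperature, should leave the alpha-centre of the acid intact.

Step 15
Reactants: 21 silyl-protected ester
Product: 22 target ([(3aR,4S,7aR)-5-[(2S)-5-hydroxypentan-2-yl]-6-methyl-3-methylidene-2-oxo-3a,4,7,7a-tetrahydro-1-benzofuran-4-yl] (2R)-2-methylbutanoate)
Conditions: HF·pyridine, THF/pyridine, 0 °C to rt
Reagents that add atoms: none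
Why: Fluoride-mediated desilylation under buffered, weakly acidic conditions that spare the allylic ester and the alpha-methylene lactone.

**Compound list**

1 | 3-methylanisole | COc1cccc(C)c1 | starting material
2 | succinic anhydride | O=C1CCC(=O)O1 | starting material
3 | 4-(4-methoxy-2-methylphenyl)-4-oxobutanoic acid | COc1ccc(C(=O)CCC(=O)O)c(C)c1 | intermediate
4 | 4-(4-methoxy-2-methylphenyl)pent-4-enoic acid | COc1ccc(C(=C)CCC(=O)O)c(C)c1 | intermediate
5 | (4S)-4-(4-methoxy-2-methylphenyl)pentanoic acid | COc1ccc([C@@H](C)CCC(=O)O)c(C)c1 | intermediate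
6 | (4S)-4-(4-methoxy-2-methylphenyl)pentan-1-ol | COc1ccc([C@@H](C)CCCO)c(C)c1 | intermediate
7 | (4S)-4-(5-bromo-4-methoxy-2-methylphenyl)pentan-1-ol | COc1cc(C)c([C@@H](C)CCCO)cc1Br | intermediate
8 | ethyl 2-[5-[(2S)-5-hydroxypentan-2-yl]-2-methoxy-4-methylphenyl]acetate | CCOC(=O)Cc1cc([C@@H](C)CCCO)c(C)cc1OC | intermediate (not isolated)
9 | 2-[5-[(2S)-5-hydroxypentan-2-yl]-2-methoxy-4-methylphenyl]acetic acid | OC(=O)Cc1cc([C@@H](C)CCCO)c(C)cc1OC | intermediate
10 | 2-[5-[(2S)-5-hydroxypentan-2-yl]-2-methoxy-4-methylcyclohexa-1,4-dien-1-yl]acetic acid | COC1=C(CC(=O)O)CC([C@@H](C)CCCO)=C(C)C1 | intermediate (not isolated)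
11 | 2-[5-[(2S)-5-hydroxypentan-2-yl]-4-methyl-2-oxocyclohex-4-en-1-yl]acetic acid (ring C1 epimers) | O=C(O)CC1CC([C@@H](C)CCCO)=C(C)CC1=O | intermediate
12 | methyl 2-[5-[(2S)-5-hydroxypentan-2-yl]-4-methyl-2-oxocyclohex-4-en-1-yl]acetate (ring C1 epimers) | COC(=O)CC1CC([C@@H](C)CCCO)=C(C)CC1=O | intermediate
13 | methyl 2-[(1R,2R)-2-hydroxy-5-[(2S)-5-hydroxypentan-2-yl]-4-methylcyclohex-4-en-1-yl]acetate | COC(=O)C[C@H]1CC([C@@H](C)CCCO)=C(C)C[C@H]1O | intermediate (not isolated)
14 | (3aR,7aR)-5-[(2S)-5-hydroxypentan-2-yl]-6-methyl-3a,4,7,7a-tetrahydro-1-benzofuran-2(3H)-one | C1C(=O)O[C@@H]2CC(C)=C([C@@H](C)CCCO)C[C@H]12 | intermediate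
15 | (3aR,7aR)-5-[(2S)-5-(tert-butyldimethylsilyloxy)pentan-2-yl]-6-methyl-3a,4,7,7a-tetrahydro-1-benzofuran-2(3H)-one | C1C(=O)O[C@@H]2CC(C)=C([C@@H](C)CCCO[Si](C)(C)C(C)(C)C)C[C@H]12 | intermediate
16 | (3aR,7aR)-5-[(2S)-5-(tert-butyldimethylsilyloxy)pentan-2-yl]-3-[(dimethylamino)methyl]-6-methyl-3a,4,7,7a-tetrahydro-1-benzofuran-2(3H)-one (C3 epimers) | CN(C)CC1C(=O)O[C@@H]2CC(C)=C([C@@H](C)CCCO[Si](C)(C)C(C)(C)C)C[C@H]12 | intermediate
17 | trimethylammoniomethyl iodide derived from 16 | C[N+](C)(C)CC1C(=O)O[C@@H]2CC(C)=C([C@@H](C)CCCO[Si](C)(C)C(C)(C)C)C[C@H]12.[I-] | intermediate (not isolated)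
18 | (3aR,7aR)-5-[(2S)-5-(tert-butyldimethylsilyloxy)pentan-2-yl]-6-methyl-3-methylidene-3a,4,7,7a-tetrahydro-1-benzofuran-2(3H)-one | C=C1C(=O)O[C@@H]2CC(C)=C([C@@H](C)CCCO[Si](C)(C)C(C)(C)C)C[C@H]12 | intermediate
19 | (3aS,4S,7aR)-5-[(2S)-5-(tert-butyldimethylsilyloxy)pentan-2-yl]-4-hydroxy-6-methyl-3-methylidene-3a,4,7,7a-tetrahydro-1-benzofuran-2(3H)-one | C=C1C(=O)O[C@@H]2CC(C)=C([C@@H](C)CCCO[Si](C)(C)C(C)(C)C)[C@@H](O)[C@H]12 | intermediate
20 | (2R)-2-methylbutanoic acid | CC[C@@H](C)C(=O)O | starting material
21 | [(3aR,4S,7aR)-5-[(2S)-5-(tert-butyldimethylsilyloxy)pentan-2-yl]-6-methyl-3-methylidene-2-oxo-3a,4,7,7a-tetrahydro-1-benzofuran-4-yl] (2R)-2-methylbutanoate | C=C1C(=O)O[C@@H]2CC(C)=C([C@@H](C)CCCO[Si](C)(C)C(C)(C)C)[C@@H](OC(=O)[C@H](C)CC)[C@H]12 | intermediate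
22 | [(3aR,4S,7aR)-5-[(2S)-5-hydroxypentan-2-yl]-6-methyl-3-methylidene-2-oxo-3a,4,7,7a-tetrahydro-1-benzofuran-4-yl] (2R)-2-methylbutanoate | C=C1C(=O)O[C@@H]2CC(C)=C([C@@H](C)CCCO)[C@@H](OC(=O)[C@H](C)CC)[C@H]12 | target

**Totals**

Total step count: 15. Longest linear sequence: 15 steps (from 3-methylanisole).

**Steps most likely to fail**

1. Step 9 (key step). C3a is activated by the ketone alone, so epimerisation may be too slow at a pH the enzyme tolerates. The reaction would then stall as a kinetic resolution of the matched half, while the unreacted half slowly moves C5=C6 into conjugation through the more acidic C7 position. Fallback, from 12 to 14: substrate-controlled reduction with LiBH(s-Bu)3 in THF at −78 °C, hydride entering equatorially on each C3a epimer, should give the cis alkoxides only. On warming and acidic work-up these are the cis-hydroxy ester 13 and its ring diastereomer, the (1S,2S)-hydroxy ester F1, which lactonise to 14 and to the (3aS,7aS)-lactone F2. The two lactones are diastereomers through C1' and would be separated by preparative chromatography; the route is rejoined at 14 at the cost of half of the material.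

2. Step 13. Oxygen may be delivered to C7 or to the C6 methyl instead of C4, or to the concave face, and the allylic alcohol may be oxidised further to the enone. Fallback, from 18 to 21: allylic oxidation is taken on purpose to the ketone level with CrO3·3,5-dimethylpyrazole in CH2Cl2 at −20 °C to give the C4 enone F3. Luche 1,2-reduction (NaBH4, CeCl3·7H2O, MeOH, −78 °C) with hydride from the convex face should give the concave (3aS,4R,7aR)-alcohol F4. Mitsunobu esterification with acid 20 (PPh3, DIAD, THF) inverts C4 and gives 21 directly, so step 14 is bypassed.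

3. Step 7. Electron transfer to the tetrasubstituted, electron-rich ring of a poorly soluble dilithium salt may be incomplete, and prolonged exposure may isomerise the 1,4-diene and lead to over-reduction. Fallback, from 6 to 12: the arm is installed after dearomatisation of a less substituted, neutral arene. Silylation of 6 (TBSCl, imidazole) gives the silyl ether F5, and Birch reduction (Li, NH3, t-BuOH) gives the dihydroanisole F6, whose protonation pattern again leaves C5=C6 and the enol ether C7a=C3a. Rh2(OAc)4-catalysed cyclopropanation of the electron-rich enol ether with methyl diazoacetate gives the methoxycyclopropane ester F7. Dilute aqueous HCl in THF opens this donor–acceptor cyclopropane at the C7a–CH bond to the gamma-keto ester and removes the silyl group, giving 12; steps 5, 6 and 8 are bypassed.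

**Further compounds**

F1 | step 9 | methyl 2-[(1S,2S)-2-hydroxy-5-[(2S)-5-hydroxypentan-2-yl]-4-methylcyclohex-4-en-1-yl]acetate | COC(=O)C[C@@H]1CC([C@@H](C)CCCO)=C(C)C[C@@H]1O
F2 | step 9 | (3aS,7aS)-5-[(2S)-5-hydroxypentan-2-yl]-6-methyl-3a,4,7,7a-tetrahydro-1-benzofuran-2(3H)-one | C1C(=O)O[C@H]2CC(C)=C([C@@H](C)CCCO)C[C@@H]12
F3 | step 13 | (3aR,7aR)-5-[(2S)-5-(tert-butyldimethylsilyloxy)pentan-2-yl]-6-methyl-3-methylidene-3a,7a-dihydro-1-benzofuran-2,4(3H,7H)-dione | C=C1C(=O)O[C@@H]2CC(C)=C([C@@H](C)CCCO[Si](C)(C)C(C)(C)C)C(=O)[C@H]12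
F4 | step 13 | (3aS,4R,7aR)-5-[(2S)-5-(tert-butyldimethylsilyloxy)pentan-2-yl]-4-hydroxy-6-methyl-3-methylidene-3a,4,7,7a-tetrahydro-1-benzofuran-2(3H)-one | C=C1C(=O)O[C@@H]2CC(C)=C([C@@H](C)CCCO[Si](C)(C)C(C)(C)C)[C@H](O)[C@H]12
F5 | step 7 | tert-butyl{[(4S)-4-(4-methoxy-2-methylphenyl)pentyl]oxy}dimethylsilane | COc1ccc([C@@H](C)CCCO[Si](C)(C)C(C)(C)C)c(C)c1
F6 | step 7 | tert-butyl{[(4S)-4-(4-methoxy-2-methylcyclohexa-1,4-dien-1-yl)pentyl]oxy}dimethylsilane | COC1=CCC([C@@H](C)CCCO[Si](C)(C)C(C)(C)C)=C(C)C1
F7 | step 7 | methyl 4-[(2S)-5-(tert-butyldimethylsilyloxy)pentan-2-yl]-1-methoxy-3-methylbicyclo[4.1.0]hept-3-ene-7-carboxylate | COC(=O)C1C2CC([C@@H](C)CCCO[Si](C)(C)C(C)(C)C)=C(C)CC12OC
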